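**Retrosynthetic overview**
- Target ⇐ 5,3'-di-O-benzyl ombuin 3-O-sulfate (hydrogenolysis of both benzyl ethers) ⇐ 5,3'-di-O-benzylombuin (O-sulfation of its only free OH, the 3-OH).
- Flavonol ⇐ flavone (C3 hydroxylation by epoxidation and rearrangement) ⇐ 2'-hydroxychalcone (oxidative cyclisation).
- Chalcone ⇐ intermolecular Claisen–Schmidt aldol condensation of an A-ring acetophenone with a B-ring benzaldehyde; this is the key C–C bond (Cα–Cβ).
- Acetophenone ⇐ phloroacetophenone (4'-O-methylation, then mono-O-benzylation); aldehyde ⇐ isovanillin (O-benzylation).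
- Ring order: rings A and B are bought; the pyranone ring C is the only ring made (step 5).

Assumption: the target has no stereocentre, so there is no enantiomer to control (the only stereo-element in the route is the (E)-alkene of the chalcone), and sulfate monoesters are written in the hydrogen-sulfate form of the target SMILES although they are handled as sodium salts until the final H+ exchange.

**Step 1**
Reactants: 1 2',4',6'-trihydroxyacetophenone (phloroacetophenone, dried monohydrate)
Product: 2 2',6'-dihydroxy-4'-methoxyacetophenone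
Conditions: Me2SO4 (1.0 eq), K2CO3 (1.05 eq), acetone, reflux, 4 h
Reagents that add atoms: dimethyl sulfate, COS(=O)(=O)OC
Why: Williamson ether synthesis in which the 4'-OH, para to the acetyl group, is the most acidic and least hydrogen-bonded phenol, so one equivalent of methylating agent goes there first.

**Step 2**
Reactants: 2 2',6'-dihydroxy-4'-methoxyacetophenone
Product: 3 2'-benzyloxy-6'-hydroxy-4'-methoxyacetophenone
Conditions: BnBr (1.05 eq), K2CO3 (1.1 eq), acetone, reflux, 6 h
Reagents that add atoms: benzyl bromide, BrCc1ccccc1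
Why: Williamson ether synthesis on a symmetric diol that stops cleanly at mono-benzylation because the remaining OH is locked in a strong hydrogen bond to the ketone.

**Step 3**
Reactants: 4 isovanillin (3-hydroxy-4-methoxybenzaldehyde)
Product: 5 3-benzyloxy-4-methoxybenzaldehyde
Conditions: BnBr (1.1 eq), K2CO3 (1.5 eq), DMF, 60 °C, 3 h
Reagents that add atoms: benzyl bromide, BrCc1ccccc1
Why: Williamson ether synthesis on the only phenol present, which masks the future 3'-OH as a hydrogenolysable benzyl ether.

**Step 4**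
Reactants: 3 2'-benzyloxy-6'-hydroxy-4'-methoxyacetophenone; 5 3-benzyloxy-4-methoxybenzaldehyde
Product: 7 (E)-1-(2-benzyloxy-6-hydroxy-4-methoxyphenyl)-3-(3-benzyloxy-4-methoxyphenyl)prop-2-en-1-one, via racemic β-hydroxy ketone aldol adduct 6 (not isolated)
Conditions: KOH (50% aq, excess), EtOH/THF, rt, 48 h; then cold 1 M HCl
Reagents that add atoms: none
Why: Claisen–Schmidt crossed aldol condensation in which the methyl-ketone enolate of 3 adds to the non-enolisable aldehyde 5 and E1cB loss of water from 6 gives the thermodynamically favoured (E)-enone, so no stereocentre survives.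

**Step 5**
Reactants: 7 (E)-1-(2-benzyloxy-6-hydroxy-4-methoxyphenyl)-3-(3-benzyloxy-4-methoxyphenyl)prop-2-en-1-one
Product: 9 5-benzyloxy-2-(3-benzyloxy-4-methoxyphenyl)-7-methoxy-4H-chromen-4-one, via racemic flavanone 8 (not isolated)
Conditions: I2 (0.1 eq), DMSO, 130 °C, 2 h; then aq Na2S2O3
Reagents that add atoms: none
Why: Iodine-catalysed oxidative cyclisation (I2/DMSO flavone synthesis), in which oxa-Michael closure of the free 2'-OH gives the flavanone and iodine-mediated dehydrogenation with DMSO as terminal oxidant gives the flavone, avoiding the aurone problem of a direct Algar–Flynn–Oyamada reaction on a 6'-substituted chalcone.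

**Step 6**
Reactants: 9 5-benzyloxy-2-(3-benzyloxy-4-methoxyphenyl)-7-methoxy-4H-chromen-4-one
Product: 11 5-benzyloxy-2-(3-benzyloxy-4-methoxyphenyl)-3-hydroxy-7-methoxy-4H-chromen-4-one (5,3'-di-O-benzylombuin), via racemic flavone 2,3-epoxide 10 (not isolated)
Conditions: DMDO (ca. 0.08 M in acetone, 3 eq), CH2Cl2, 0 °C to rt, 16 h, dark; then p-TsOH·H2O (0.1 eq), CH2Cl2, rt, 1 h
Reagents that add atoms: dimethyldioxirane, CC1(C)OO1
Why: Dioxirane epoxidation of the electron-rich C2=C3 bond of the 5-alkoxyflavone followed by acid-catalysed epoxide opening at C2 and loss of H-3 gives the aromatised 3-hydroxyflavone, and the transient stereocentres of 10 are destroyed.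

**Step 7**
Reactants: 11 5,3'-di-O-benzylombuin
Product: 12 5-benzyloxy-2-(3-benzyloxy-4-methoxyphenyl)-7-methoxy-4-oxo-4H-chromen-3-yl hydrogen sulfate (handled as its sodium salt)
Conditions: SO3·pyridine (6 eq), pyridine, 50 °C, 12 h; then aq NaHCO3 to pH 8, evaporate, Sephadex LH-20/C18
Reagents that add atoms: sulfur trioxide pyridine complex, O=S(=O)([O-])[n+]1ccccc1
Why: O-sulfation with an SO3–amine complex is unambiguous because the 3-OH is the only free hydroxyl in 11, and the mildly basic work-up keeps the acid-labile sulfate monoester as a stable salt.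

**Step 8**
Reactants: 12 5,3'-di-O-benzylombuin 3-O-sulfate
Product: 13 ombuin 3-O-sulfate (5-hydroxy-2-(3-hydroxy-4-methoxyphenyl)-7-methoxy-4-oxo-4H-chromen-3-yl hydrogen sulfate)
Conditions: H2 (1 atm), 10% Pd/C, MeOH/THF/H2O, rt, 3 h; filter; Dowex 50W-X8 (H+), 0 °C, lyophilise
Reagents that add atoms: none
Why: Catalytic hydrogenolysis cleaves both benzyl ethers under neutral conditions that leave the aryl sulfate, the methyl ethers and the flavonol core intact, and cold cation exchange then gives the hydrogen-sulfate form.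

**Compound list**
1 | 2',4',6'-trihydroxyacetophenone | CC(=O)c1c(O)cc(O)cc1O | starting material
2 | 2',6'-dihydroxy-4'-methoxyacetophenone | CC(=O)c1c(O)cc(OC)cc1O | intermediate
3 | 2'-benzyloxy-6'-hydroxy-4'-methoxyacetophenone | CC(=O)c1c(O)cc(OC)cc1OCc1ccccc1 | intermediate
4 | isovanillin (3-hydroxy-4-methoxybenzaldehyde) | COc1ccc(C=O)cc1O | starting material
5 | 3-benzyloxy-4-methoxybenzaldehyde | COc1ccc(C=O)cc1OCc1ccccc1 | intermediate
6 | 1-(2-benzyloxy-6-hydroxy-4-methoxyphenyl)-3-(3-benzyloxy-4-methoxyphenyl)-3-hydroxypropan-1-one (racemic aldol adduct, not isolated) | COc1cc(O)c(C(=O)CC(O)c2ccc(OC)c(OCc3ccccc3)c2)c(OCc2ccccc2)c1 | intermediate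
7 | (E)-1-(2-benzyloxy-6-hydroxy-4-methoxyphenyl)-3-(3-benzyloxy-4-methoxyphenyl)prop-2-en-1-one (chalcone) | COc1cc(O)c(C(=O)/C=C/c2ccc(OC)c(OCc3ccccc3)c2)c(OCc2ccccc2)c1 | intermediate
8 | 5-benzyloxy-2-(3-benzyloxy-4-methoxyphenyl)-7-methoxychroman-4-one (racemic flavanone, not isolated) | COc1cc(OCc2ccccc2)c2c(c1)OC(c1ccc(OC)c(OCc3ccccc3)c1)CC2=O | intermediate
9 | 5-benzyloxy-2-(3-benzyloxy-4-methoxyphenyl)-7-methoxy-4H-chromen-4-one (flavone) | COc1cc(OCc2ccccc2)c2c(=O)cc(-c3ccc(OC)c(OCc4ccccc4)c3)oc2c1 | intermediate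
10 | 2,3-epoxide of flavone 9 (racemic, cis-fused 2,3-epoxyflavanone, not isolated) | COc1cc(OCc2ccccc2)c2c(c1)OC1(c3ccc(OC)c(OCc4ccccc4)c3)OC1C2=O | intermediate
11 | 5-benzyloxy-2-(3-benzyloxy-4-methoxyphenyl)-3-hydroxy-7-methoxy-4H-chromen-4-one (5,3'-di-O-benzylombuin) | COc1cc(OCc2ccccc2)c2c(=O)c(O)c(-c3ccc(OC)c(OCc4ccccc4)c3)oc2c1 | intermediate
12 | 5-benzyloxy-2-(3-benzyloxy-4-methoxyphenyl)-7-methoxy-4-oxo-4H-chromen-3-yl hydrogen sulfate | COc1cc(OCc2ccccc2)c2c(=O)c(OS(=O)(=O)O)c(-c3ccc(OC)c(OCc4ccccc4)c3)oc2c1 | intermediate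
13 | ombuin 3-O-sulfate (achiral) | COc1cc(O)c2c(=O)c(OS(=O)(=O)O)c(-c3ccc(OC)c(O)c3)oc2c1 | target

**Totals**
Total step count: 8.
Longest linear sequence: 7 steps (steps 1, 2, 4, 5, 6, 7, 8); step 3 is a one-step branch.

**Three steps most likely to fail, with fallbacks**

Step 6 (DMDO hydroxylation): the risks are incomplete epoxidation and slow oxidation at the benzylic ether CH2 groups. The fallback sets out from flavone 9 and uses a nucleophilic C3 anion instead of electrophilic epoxidation. LDA in THF at −78 °C deprotonates C3 to give the 3-lithioflavone F1. Trapping with B(OMe)3 gives the dimethyl flavon-3-ylboronate F2. Oxidation with H2O2/AcOH at 0 °C converts the C–B bond into C–OH, and the route is rejoined at flavonol 11.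

Step 7 (sulfation): the risks are sluggish reaction of the chelated, hindered 3-OH with the SO3–amine complex and loss of the ionic product on purification. The fallback sets out from 11 and uses a masked sulfate. 2,2,2-Trichloroethyl chlorosulfate with Et3N and DMAP in THF (0 °C to rt) gives the neutral, chromatographable 3-O-(2,2,2-trichloroethyl) sulfate diester F3. Zn dust and HCO2NH4 in MeOH at rt then remove the trichloroethyl group by reductive β-elimination, and the route is rejoined at sulfate 12.

Step 8 (hydrogenolysis next to the sulfate): the risks are desulfation or slow debenzylation. The fallback sets out from 11 and reverses the order of events. Hydrogenolysis first (H2, Pd/C, THF/MeOH) gives ombuin F4. Regioselective sulfation with Bu4N·HSO4 and DCC in pyridine at 4 °C then takes the 3-OH, because the 7- and 4'-OH are methylated, the 5-OH is strongly chelated and the 3'-OH is the least acidic. After cation exchange the route is rejoined at target 13.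

**Further compounds**
F1 | step 6 | 5-benzyloxy-2-(3-benzyloxy-4-methoxyphenyl)-3-lithio-7-methoxy-4H-chromen-4-one | COc1cc(OCc2ccccc2)c2c(=O)c([Li])c(-c3ccc(OC)c(OCc4ccccc4)c3)oc2c1
F2 | step 6 | dimethyl [5-benzyloxy-2-(3-benzyloxy-4-methoxyphenyl)-7-methoxy-4-oxo-4H-chromen-3-yl]boronate | COc1cc(OCc2ccccc2)c2c(=O)c(B(OC)OC)c(-c3ccc(OC)c(OCc4ccccc4)c3)oc2c1
F3 | step 7 | 5-benzyloxy-2-(3-benzyloxy-4-methoxyphenyl)-7-methoxy-4-oxo-4H-chromen-3-yl 2,2,2-trichloroethyl sulfate | COc1cc(OCc2ccccc2)c2c(=O)c(OS(=O)(=O)OCC(Cl)(Cl)Cl)c(-c3ccc(OC)c(OCc4ccccc4)c3)oc2c1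
F4 | step 8 | ombuin (3,5-dihydroxy-2-(3-hydroxy-4-methoxyphenyl)-7-methoxy-4H-chromen-4-one) | COc1cc(O)c2c(=O)c(O)c(-c3ccc(OC)c(O)c3)oc2c1
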